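## Retrosynthetic overview
- Disconnect the C5 tertiary alcohol (installed last, by oxidative hydration of C5–H through a vinylogous oxocarbenium) and the C11 ester (the (R)-acyloxy acid comes from D-valine, **2**).
- Disconnect the C8 chlorohydrin to an 8-methylene compound. The C7 oxygen and the C8 exocyclic methylene form together in the key step, a [2,3]-sigmatropic (Mislow–Evans) rearrangement of the C10 allylic sulfoxide.
- Geniposide (**1**) supplies the cyclopentane and dihydropyran rings and the C1/C5/C9 stereocenters, so no ring is built. The glucoside becomes the isovalerate acylal, and the C11 ester is reduced and re-acylated after chlorohydrin formation, because the ester deactivates the enol ether toward Cl⁺.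

Assumption: geniposide's (1S,4aS,7aS) configuration matches the target's C1/C5/C9 (with 5-OH replacing 5-H). The C1 configuration is retained in step 4.

## Route

**Step 1**
Reactants: **2** D-valine
Product: **3** (R)-2-hydroxy-3-methylbutanoic acid
Conditions: NaNO₂, 1 M H₂SO₄, 0 °C → rt
Reagents that add atoms: water (O)
Why: Diazotization of the α-amino acid proceeds with double inversion through an α-lactone, so the (R) centre is retained (diazotization/hydroxylation).

**Step 2**
Reactants: **3**
Product: **4** (R)-2-(isovaleryloxy)-3-methylbutanoic acid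
Conditions: iPrCH₂COCl (2.2 equiv), pyridine, CH₂Cl₂, 0 °C; then aqueous workup
Reagents that add atoms: isovaleryl chloride, CC(C)CC(=O)Cl
Why: The hydroxyl is acylated, and the transient mixed anhydride hydrolyses on workup; the stereocenter is untouched.

**Step 3**
Reactants: **1** geniposide
Product: **5** geniposide pentaacetate
Conditions: Ac₂O, pyridine, DMAP (cat.), rt
Reagents that add atoms: acetic anhydride, CC(=O)OC(C)=O
Why: The glucose hydroxyls are masked, which makes the sugar a leaving group in step 4 and leaves C10-OAc as an allylic acetate for the Pd step (O-acylation).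

**Step 4**
Reactants: **5**
Product: **6** methyl (1S,4aS,7aS)-7-(acetoxymethyl)-1-(isovaleryloxy)-1,4a,5,7a-tetrahydrocyclopenta[c]pyran-4-carboxylate
Conditions: (iPrCH₂CO)₂O (6 equiv), TMSOTf (0.5 equiv), CH₂Cl₂, −20 → 0 °C
Reagents that add atoms: isovaleric anhydride, CC(C)CC(=O)OC(=O)CC(C)C
Why: Lewis-acid cleavage on the sugar side (2′-OAc participation) releases the aglycone lactol oxygen, which is trapped as the isovalerate acylal; C1, C5 and C9 are untouched, and the glucose ends up as its pentaacetate by-product (acylal exchange).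

**Step 5**
Reactants: **6**
Product: **7** 10-phenylthio analogue of **6** (C10–SPh)
Conditions: PhSH, Et₃N, Pd(PPh₃)₄ (5 mol%), THF, rt
Reagents that add atoms: thiophenol, Sc1ccccc1
Why: Pd(0) ionizes only the primary allylic C10 acetate, and the soft thiolate attacks the less hindered π-allyl terminus C10, keeping the C7=C8 alkene (Tsuji–Trost substitution).

**Step 6**
Reactants: **7**
Product: **8** C10 allylic sulfoxide (mixture of S epimers)
Conditions: NaIO₄, MeOH/H₂O, 0 °C
Reagents that add atoms: sodium periodate, [Na+].[O-]I(=O)(=O)=O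
Why: Periodate oxidizes the sulfide selectively, leaving the deactivated enol ether and the esters untouched.

**Step 7 (key step)**
Reactants: **8**
Product: **9** 7-hydroxy-8-methylene compound (C7–OH on the same face as H5/H9)
Conditions: P(OMe)₃ (3 equiv), MeOH, 25 → 50 °C
Reagents that add atoms: none
Why: The allyl sulfoxide undergoes a suprafacial [2,3]-sigmatropic (Mislow–Evans) shift to the sulfenate, which forms on the convex face defined by the cis-fused C5/C9 centres, and the phosphite cleaves S–O irreversibly, so the C7–O bond forms on that face and the C8 exocyclic methylene appears.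

**Step 8**
Reactants: **9**
Product: **10** 7-O-acetyl compound
Conditions: Ac₂O, pyridine, DMAP (cat.), CH₂Cl₂, 0 °C → rt
Reagents that add atoms: acetic anhydride, CC(=O)OC(C)=O
Why: The secondary allylic alcohol is acetylated with no change at C7 (O-acylation).

**Step 9**
Reactants: **10**
Product: **11** 8-(chloromethyl)-8-hydroxy compound
Conditions: NCS, H₂O/acetone (1:4), 0 °C
Reagents that add atoms: N-chlorosuccinimide, O=C1CCC(=O)N1Cl; water, O
Why: Chloronium formation on the exocyclic methylene is followed by Markovnikov opening at tertiary C8, so Cl ends on C10 and OH on C8; the C4 ester keeps the enol ether unreactive, and the stereo outcome comes from the ring (OH trans to 7-OAc) (chlorohydrin formation).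

**Step 10**
Reactants: **11**
Product: **12** C11 carboxylic acid
Conditions: Me₃SnOH, 1,2-DCE, 80 °C
Reagents that add atoms: trimethyltin hydroxide, C[Sn](C)(C)O
Why: This neutral, chemoselective methyl-ester cleavage spares the acetate and acylal and avoids base-induced epoxide closure of the chlorohydrin (ester hydrolysis).

**Step 11**
Reactants: **12**
Product: **13** C11 primary allylic alcohol
Conditions: i-BuOCOCl, NMM, THF, −15 °C; then NaBH₄, MeOH, 0 °C
Reagents that add atoms: none
Why: The mixed anhydride is reduced selectively, whereas the other esters and the chloride are inert to NaBH₄ at 0 °C (acid → alcohol reduction).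

**Step 12**
Reactants: **13**, **4**
Product: **14** 5-deoxy volvaltrate B (C11 ester of **4**)
Conditions: EDC·HCl, DMAP, CH₂Cl₂, 0 °C
Reagents that add atoms: none
Why: Only the primary allylic hydroxyl is acylated, the tertiary C8–OH does not react, and cold, mild conditions preserve the α-stereocenter of **4** (Steglich esterification).

**Step 13**
Reactants: **14**
Product: **15** volvaltrate B
Conditions: DDQ (1.2 equiv), 2,6-di-tert-butylpyridine, THF/H₂O 9:1, 0 °C → rt
Reagents that add atoms: water, O
Why: DDQ abstracts the hydridic C5–H (allylic and vinylogous to O2) to give a stabilized oxocarbenium/allyl cation, and water captures it at tertiary C5 on the convex face, giving the cis-fused 5-OH (H5 and H9 cis) while the enol ether is regenerated (DDQ dehydrogenative hydroxylation).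

## Compound list
1 | geniposide | C([C@@H]1[C@H]([C@@H]([C@H]([C@@H](O1)O[C@@H]2OC=C(C(=O)OC)[C@H]3CC=C(CO)[C@@H]23)O)O)O)O | starting material
2 | D-valine | CC(C)[C@H](C(=O)O)N | starting material
3 | (R)-2-hydroxy-3-methylbutanoic acid | OC(=O)[C@H](O)C(C)C | intermediate
4 | (R)-2-(isovaleryloxy)-3-methylbutanoic acid | OC(=O)[C@H](OC(=O)CC(C)C)C(C)C | intermediate
5 | geniposide pentaacetate | C([C@@H]1[C@H]([C@@H]([C@H]([C@@H](O1)O[C@@H]2OC=C(C(=O)OC)[C@H]3CC=C(COC(C)=O)[C@@H]23)OC(C)=O)OC(C)=O)OC(C)=O)OC(C)=O | intermediate
6 | 10-O-acetyl-1-O-isovalerylgenipin (methyl ester) | COC(=O)C1=CO[C@@H](OC(=O)CC(C)C)[C@@H]2C(COC(C)=O)=CC[C@H]12 | intermediate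
7 | 10-phenylthio analogue of 6 | COC(=O)C1=CO[C@@H](OC(=O)CC(C)C)[C@@H]2C(CSc3ccccc3)=CC[C@H]12 | intermediate
8 | C10 allylic sulfoxide | COC(=O)C1=CO[C@@H](OC(=O)CC(C)C)[C@@H]2C(CS(=O)c3ccccc3)=CC[C@H]12 | intermediate
9 | 7-hydroxy-8-methylene compound | COC(=O)C1=CO[C@@H](OC(=O)CC(C)C)[C@@H]2C(=C)[C@@H](O)C[C@H]12 | intermediate
10 | 7-acetoxy-8-methylene compound | COC(=O)C1=CO[C@@H](OC(=O)CC(C)C)[C@@H]2C(=C)[C@@H](OC(C)=O)C[C@H]12 | intermediate
11 | 7-acetoxy-8-(chloromethyl)-8-hydroxy methyl ester | COC(=O)C1=CO[C@@H](OC(=O)CC(C)C)[C@@H]2[C@@](O)(CCl)[C@@H](OC(C)=O)C[C@H]12 | intermediate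
12 | C11 carboxylic acid | OC(=O)C1=CO[C@@H](OC(=O)CC(C)C)[C@@H]2[C@@](O)(CCl)[C@@H](OC(C)=O)C[C@H]12 | intermediate
13 | C11 primary alcohol | OCC1=CO[C@@H](OC(=O)CC(C)C)[C@@H]2[C@@](O)(CCl)[C@@H](OC(C)=O)C[C@H]12 | intermediate
14 | 5-deoxy volvaltrate B | O=C(OCC1=CO[C@@H](OC(=O)CC(C)C)[C@@H]2[C@@](O)(CCl)[C@@H](OC(C)=O)C[C@H]12)[C@H](OC(=O)CC(C)C)C(C)C | intermediate
15 | volvaltrate B | CC(=O)O[C@H]1C[C@]2(O)C(COC(=O)[C@H](OC(=O)CC(C)C)C(C)C)=CO[C@@H](OC(=O)CC(C)C)[C@@H]2[C@@]1(O)CCl | target

## Totals
Total steps: 13. Longest linear sequence: 11 (geniposide → volvaltrate B, steps 3–13).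

## Three steps most likely to fail
1. **Step 13 (C5–H oxidative hydration).** Water may capture at C3 instead of C5, or the cation may lose H6 to give the 5,6-diene. Fallback: DDQ dehydrogenation to the 5,6-diene, then Co(acac)₂/PhSiH₃/O₂ Mukaiyama hydration, which installs the tertiary C5–OH by a radical mechanism.
2. **Step 4 (glucoside → isovalerate acylal).** Acetate may transfer to C1 instead, or C1 may epimerize. Fallback: deglycosylate geniposide enzymatically with β-glucosidase (or buy genipin), then acylate C1 and C10 with isovaleryl chloride and carry on from step 5.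
3. **Step 9 (chlorohydrin).** NCS may attack the enol ether, or the wrong C8 face may be attacked. Fallback: bypass steps 5–9 by converting C10–OH to CH₂Cl, epoxidizing C7=C8 on the convex face with DMDO, and opening the epoxide at tertiary C8 with water (trans), then selectively acetylating the C7 hydroxyl.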